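**Plan**

- Numbering: C1 is the amide carbonyl, the chain runs to C15, the ring is C16–C21 with N on C20. C7 of the 19-membered lactam is an allylic carbinol lying between the C6 methyl stereocentre and the (E)-trisubstituted C8=C9 alkene; this is the mark of a vinylmetal-to-aldehyde addition, and the ring is opened there.
- Cuts, in retrosynthetic order: quinone to the C18/C21 dimethyl ether (carbamate and C15 silyl ether adjusted); C7–C8 (vinyl iodide plus aldehyde, opens the macrocycle); N–C1 amide (aniline C8–C21 plus dienoic acid C1–C7); then C9–C10 (propynyl/epoxide), C11–C12 (propenyl/aldehyde), C14–C15 (crotyl/aryl aldehyde) and the C2=C3 and C4=C5 olefinations.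
- Forward: the chain grows from the nitro-aryl aldehyde (C15 to C8), the nitro group is reduced and acylated with the C1–C7 acid, C7 is oxidised, the only new ring (19-membered) closes by CrCl2/NiCl2 coupling, then carbamate, desilylation and quinone.
- Stereocentres: C14/C15 from Brown (Z)-crotylboration; C12 from a ligand-controlled alkenylzinc addition; C10/C11 from Sharpless epoxidation and invertive alkynylalane opening; C6 from the (R)-Roche ester; C7 from Felkin addition during ring closure.
- Alkenes: 2E from a stabilised Wittig ylide, 4Z from Still–Gennari olefination, 8E from syn-hydrostannation/iodination with retention in the coupling.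

Key step: step 21

Remark: the target is read as 2E,4Z,8E and 6S,7R,10S,11R,12S,14S,15R in the numbering above.
Remark: the (R)-enantiomer of methyl 3-hydroxy-2-methylpropanoate is required, because its ester carbon becomes C5 and its CH2OH carbon becomes C7, which gives 6S.
Remark: in the last step both quinone oxygens are taken from water and both O-methyl groups leave as methanol.

**Route**

Step 1
Reactants: 1 2-hydroxy-5-methoxy-3-nitrobenzaldehyde
Product: 2 2,5-dimethoxy-3-nitrobenzaldehyde
Conditions: MeI, K2CO3, DMF, rt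
Reagents that add atoms: iodomethane, CI
Why: Williamson O-methylation of the acidic ortho-nitrophenol, for which carbonate is a sufficient base and which leaves the formyl group untouched.

Step 2
Reactants: 2 2,5-dimethoxy-3-nitrobenzaldehyde
Product: 4 (1R,2S)-1-(2,5-dimethoxy-3-nitrophenyl)-2-methylbut-3-en-1-ol, via diisopinocampheylborinate ester 3 (not isolated)
Conditions: cis-but-2-ene, n-BuLi, KOt-Bu, THF, −78 → −45 °C; (+)-Ipc2BOMe, −78 °C; BF3·OEt2; then 2, −78 °C; NaOH, H2O2, 0 °C → rt
Reagents that add atoms: (Z)-but-2-ene, C/C=C\C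
Why: Brown asymmetric (Z)-crotylboration, in which the closed chair transition state turns the Z geometry into the 14,15-syn pair and the isopinocampheyl groups of the (−)-α-pinene series direct the crotyl group to the Re face of the aldehyde, which should set 15R and 14S.

Step 3
Reactants: 4 (1R,2S)-1-(2,5-dimethoxy-3-nitrophenyl)-2-methylbut-3-en-1-ol
Product: 5 tert-butyl{[(1R,2S)-1-(2,5-dimethoxy-3-nitrophenyl)-2-methylbut-3-en-1-yl]oxy}dimethylsilane
Conditions: TBSOTf, 2,6-lutidine, CH2Cl2, 0 °C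
Reagents that add atoms: tert-butyldimethylsilyl trifluoromethanesulfonate, CC(C)(C)[Si](C)(C)OS(=O)(=O)C(F)(F)F
Why: silylation of a hindered secondary benzylic alcohol with the silyl triflate and a non-nucleophilic base, which blocks C15 until the end.

Step 4
Reactants: 5 tert-butyl{[(1R,2S)-1-(2,5-dimethoxy-3-nitrophenyl)-2-methylbut-3-en-1-yl]oxy}dimethylsilane
Product: 7 (3S,4R)-4-(tert-butyldimethylsilyloxy)-4-(2,5-dimethoxy-3-nitrophenyl)-3-methylbutan-1-ol, via B-alkyl-9-borabicyclo[3.3.1]nonane 6 (not isolated)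
Conditions: 9-BBN, THF, 0 °C → rt; then NaOH, H2O2, 0 °C
Reagents that add atoms: hydrogen peroxide, OO
Why: anti-Markovnikov hydroboration of the terminal alkene by the bulky borane followed by oxidation with retention, both of which leave the nitroarene and the silyl ether alone.

Step 5
Reactants: 7 (3S,4R)-4-(tert-butyldimethylsilyloxy)-4-(2,5-dimethoxy-3-nitrophenyl)-3-methylbutan-1-ol
Product: 8 (3S,4R)-4-(tert-butyldimethylsilyloxy)-4-(2,5-dimethoxy-3-nitrophenyl)-3-methylbutanal
Conditions: Dess–Martin periodinane, NaHCO3, CH2Cl2, 0 °C → rt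
Reagents that add atoms: none
Why: Dess–Martin oxidation of a primary alcohol under buffered neutral conditions, and the new aldehyde (C12) has no stereocentre at its α-carbon.

Step 6
Reactants: 8 (3S,4R)-4-(tert-butyldimethylsilyloxy)-4-(2,5-dimethoxy-3-nitrophenyl)-3-methylbutanal
Product: 9 (2E,4S,6S,7R)-7-(tert-butyldimethylsilyloxy)-7-(2,5-dimethoxy-3-nitrophenyl)-6-methylhept-2-en-4-ol
Conditions: propyne, Cy2BH, toluene, 0 °C → rt; Et2Zn, −78 °C; (+)-MIB (5 mol %); then 8, −20 → 0 °C; aq. NH4Cl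
Reagents that add atoms: propyne, CC#C
Why: catalytic asymmetric alkenylzinc addition (syn-hydroboration of propyne to the (E)-alkenylborane, boron-to-zinc exchange, amino-alcohol-accelerated 1,2-addition), in which the (+)-enantiomer of 3-exo-morpholinoisoborneol is chosen to deliver the propenyl group to the Re face and so set 12S, and the organozinc should tolerate the nitro group.

Step 7
Reactants: 9 (2E,4S,6S,7R)-7-(tert-butyldimethylsilyloxy)-7-(2,5-dimethoxy-3-nitrophenyl)-6-methylhept-2-en-4-ol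
Product: 10 (1S,3S,4R)-4-(tert-butyldimethylsilyloxy)-4-(2,5-dimethoxy-3-nitrophenyl)-3-methyl-1-[(2S,3S)-3-methyloxiran-2-yl]butan-1-ol
Conditions: Ti(Oi-Pr)4, L-(+)-diisopropyl tartrate, t-BuOOH, 4 Å molecular sieves, CH2Cl2, −20 °C
Reagents that add atoms: tert-butyl hydroperoxide, CC(C)(C)OO
Why: Sharpless asymmetric epoxidation of a secondary (E)-allylic alcohol in its matched sense, where with the L-(+)-tartrate the (12S) alcohol is the fast-reacting isomer and should give the erythro trans-epoxide (10S,11S as oxirane descriptors) while any minor C12 epimer is left behind.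

Step 8
Reactants: 10 (1S,3S,4R)-4-(tert-butyldimethylsilyloxy)-4-(2,5-dimethoxy-3-nitrophenyl)-3-methyl-1-[(2S,3S)-3-methyloxiran-2-yl]butan-1-ol
Product: 11 (1R,2S,4S,5R,6S)-1-(tert-butyldimethylsilyloxy)-1-(2,5-dimethoxy-3-nitrophenyl)-2,6-dimethylnon-7-yne-4,5-diol
Conditions: propyne, n-BuLi, toluene/THF, −78 → 0 °C; Et2AlCl, 0 °C; then 10, toluene, 0 °C → rt; aq. potassium sodium tartrate
Reagents that add atoms: propyne, CC#C
Why: alkoxide-directed opening of a 2,3-epoxy alcohol by an alkynylalane at the epoxide carbon remote from the carbinol (C10) with inversion, which should turn the trans-epoxide into the 10,11-syn methyl/hydroxyl pair (10S) and bring in C8, C9 and the C8 methyl group.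

Step 9
Reactants: 11 (1R,2S,4S,5R,6S)-1-(tert-butyldimethylsilyloxy)-1-(2,5-dimethoxy-3-nitrophenyl)-2,6-dimethylnon-7-yne-4,5-diol
Product: 12 tert-butyl{[(1R,2S,4S,5R,6S)-1-(2,5-dimethoxy-3-nitrophenyl)-4,5-dimethoxy-2,6-dimethylnon-7-yn-1-yl]oxy}dimethylsilane
Conditions: Me3OBF4, 1,8-bis(dimethylamino)naphthalene, 4 Å molecular sieves, CH2Cl2, rt
Reagents that add atoms: trimethyloxonium tetrafluoroborate, C[O+](C)C.F[B-](F)(F)F
Why: exhaustive O-methylation with an oxonium salt and a hindered amine base, a non-basic etherification that avoids silyl migration from C15 to the diol.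

Step 10
Reactants: 12 tert-butyl{[(1R,2S,4S,5R,6S)-1-(2,5-dimethoxy-3-nitrophenyl)-4,5-dimethoxy-2,6-dimethylnon-7-yn-1-yl]oxy}dimethylsilane
Product: 14 tert-butyl{[(1R,2S,4S,5R,6S,7E)-1-(2,5-dimethoxy-3-nitrophenyl)-8-iodo-4,5-dimethoxy-2,6-dimethylnon-7-en-1-yl]oxy}dimethylsilane, via (E)-vinylstannane 13 (not isolated)
Conditions: Bu3SnH, PdCl2(PPh3)2 (cat.), THF, 0 °C → rt; then I2, CH2Cl2, 0 °C
Reagents that add atoms: iodine, II
Why: palladium-catalysed syn-hydrostannation should place tin on the less hindered alkyne carbon C8 (remote from the branched C10), and iododestannylation with retention then gives the (E)-vinyl iodide, the nitroarene being inert to iodine.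

Step 11
Reactants: 14 tert-butyl{[(1R,2S,4S,5R,6S,7E)-1-(2,5-dimethoxy-3-nitrophenyl)-8-iodo-4,5-dimethoxy-2,6-dimethylnon-7-en-1-yl]oxy}dimethylsilane
Product: 15 3-[(1R,2S,4S,5R,6S,7E)-1-(tert-butyldimethylsilyloxy)-8-iodo-4,5-dimethoxy-2,6-dimethylnon-7-en-1-yl]-2,5-dimethoxyaniline
Conditions: Fe powder, NH4Cl, EtOH/H2O, 70 °C
Reagents that add atoms: none
Why: Béchamp-type nitro reduction by iron in a near-neutral medium, which should spare the vinyl iodide and the benzylic silyl ether.

Step 12
Reactants: 16 methyl (R)-3-hydroxy-2-methylpropanoate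
Product: 17 methyl (R)-3-(tert-butyldimethylsilyloxy)-2-methylpropanoate
Conditions: TBSCl, imidazole, DMF, rt
Reagents that add atoms: tert-butyldimethylsilyl chloride, CC(C)(C)[Si](C)(C)Cl
Why: standard silylation of a primary alcohol, which protects the future C7 oxygen.

Step 13
Reactants: 17 methyl (R)-3-(tert-butyldimethylsilyloxy)-2-methylpropanoate
Product: 18 (R)-3-(tert-butyldimethylsilyloxy)-2-methylpropanal
Conditions: i-Bu2AlH, CH2Cl2, −78 °C; aq. potassium sodium tartrate
Reagents that add atoms: none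
Why: low-temperature half-reduction of the ester through its tetrahedral aluminium hemiacetal, cold enough that the α-stereocentre (the future C6) should not epimerise.

Step 14
Reactants: 18 (R)-3-(tert-butyldimethylsilyloxy)-2-methylpropanal
Product: 19 methyl (2Z,4S)-5-(tert-butyldimethylsilyloxy)-4-methylpent-2-enoate
Conditions: (CF3CH2O)2P(O)CH2CO2Me, KN(SiMe3)2, 18-crown-6, THF, −78 °C
Reagents that add atoms: methyl 2-[bis(2,2,2-trifluoroethoxy)phosphoryl]acetate, COC(=O)CP(=O)(OCC(F)(F)F)OCC(F)(F)F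
Why: Still–Gennari olefination, in which the electron-poor phosphonate and the dissociated potassium counter-ion make elimination fast and kinetic, which should give the (Z)-enoate (the C4=C5 alkene).

Step 15
Reactants: 19 methyl (2Z,4S)-5-(tert-butyldimethylsilyloxy)-4-methylpent-2-enoate
Product: 20 (2Z,4S)-5-(tert-butyldimethylsilyloxy)-4-methylpent-2-en-1-ol
Conditions: i-Bu2AlH (2.2 equiv), CH2Cl2, −78 °C
Reagents that add atoms: none
Why: 1,2-reduction of the enoate to the allylic alcohol by the aluminium hydride, which keeps the Z geometry.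

Step 16
Reactants: 20 (2Z,4S)-5-(tert-butyldimethylsilyloxy)-4-methylpent-2-en-1-ol
Product: 22 ethyl (2E,4Z,6S)-7-(tert-butyldimethylsilyloxy)-2,6-dimethylhepta-2,4-dienoate, via (Z)-enal 21 (not isolated)
Conditions: MnO2, Ph3P=C(CH3)CO2Et, CH2Cl2, rt
Reagents that add atoms: (1-ethoxycarbonylethylidene)triphenylphosphorane, CCOC(=O)C(C)=P(c1ccccc1)(c1ccccc1)c1ccccc1
Why: tandem allylic oxidation and Wittig olefination, in which the stabilised ylide traps the (Z)-enal as it forms, before it can isomerise, and should give the (2E)-trisubstituted alkene.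

Step 17
Reactants: 22 ethyl (2E,4Z,6S)-7-(tert-butyldimethylsilyloxy)-2,6-dimethylhepta-2,4-dienoate
Product: 23 (2E,4Z,6S)-7-(tert-butyldimethylsilyloxy)-2,6-dimethylhepta-2,4-dienoic acid
Conditions: LiOH, THF/MeOH/H2O, rt; then dilute HCl to pH 4, 0 °C
Reagents that add atoms: lithium hydroxide, [Li+].[OH-]
Why: saponification of the dienoate, which the primary silyl ether and the diene geometry should survive.

Step 18
Reactants: 23 (2E,4Z,6S)-7-(tert-butyldimethylsilyloxy)-2,6-dimethylhepta-2,4-dienoic acid; 15 3-[(1R,2S,4S,5R,6S,7E)-1-(tert-butyldimethylsilyloxy)-8-iodo-4,5-dimethoxy-2,6-dimethylnon-7-en-1-yl]-2,5-dimethoxyaniline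
Product: 25 N-{3-[(1R,2S,4S,5R,6S,7E)-1-(tert-butyldimethylsilyloxy)-8-iodo-4,5-dimethoxy-2,6-dimethylnon-7-en-1-yl]-2,5-dimethoxyphenyl}-(2E,4Z,6S)-7-(tert-butyldimethylsilyloxy)-2,6-dimethylhepta-2,4-dienamide, via acid chloride 24 (not isolated)
Conditions: 1-chloro-N,N,2-trimethylprop-1-en-1-amine, CH2Cl2, 0 °C → rt; then 15, pyridine, CH2Cl2, 0 °C → rt
Reagents that add atoms: none
Why: amide formation through the acid chloride, made under neutral conditions with the α-chloroenamine so that no HCl can isomerise the (4Z)-alkene, followed by N-acylation of the moderately hindered aniline.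

Step 19
Reactants: 25 the bis-silyl seco anilide
Product: 26 N-{3-[(1R,2S,4S,5R,6S,7E)-1-(tert-butyldimethylsilyloxy)-8-iodo-4,5-dimethoxy-2,6-dimethylnon-7-en-1-yl]-2,5-dimethoxyphenyl}-(2E,4Z,6S)-7-hydroxy-2,6-dimethylhepta-2,4-dienamide
Conditions: HF·pyridine, excess pyridine, THF, 0 °C
Reagents that add atoms: none
Why: selective fluoride-mediated desilylation, in which the unhindered primary C7 silyl ether should be cleaved well before the secondary benzylic C15 silyl ether flanked by the C14 methyl group and the ortho methoxy group.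

Step 20
Reactants: 26 the C7 alcohol of the seco anilide
Product: 27 N-{3-[(1R,2S,4S,5R,6S,7E)-1-(tert-butyldimethylsilyloxy)-8-iodo-4,5-dimethoxy-2,6-dimethylnon-7-en-1-yl]-2,5-dimethoxyphenyl}-(2E,4Z,6S)-2,6-dimethyl-7-oxohepta-2,4-dienamide
Conditions: Dess–Martin periodinane, NaHCO3, CH2Cl2, 0 °C; rapid filtration, used at once
Reagents that add atoms: none
Why: buffered Dess–Martin oxidation gives the aldehyde without base, which matters because C6 is both α to the carbonyl and allylic, so the product is not stored or chromatographed at length.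

Step 21
Reactants: 27 the seco anilide with C8 vinyl iodide and C7 aldehyde
Product: 28 macrocyclic C7 allylic alcohol (2E,4Z,8E; 6S,7R,10S,11R,12S,14S,15R; 15-O-tert-butyldimethylsilyl; 11,12,18,21-tetramethoxy; 19-membered lactam)
Conditions: CrCl2 (15 equiv), NiCl2 (1 mol % of the CrCl2), degassed DMSO/THF, rt, slow addition of 27 to a final concentration near 2 mM
Reagents that add atoms: none
Why: Zerovalent nickel, formed from NiCl2 by divalent chromium, inserts into the C8–I bond with retention of the alkene geometry; the vinyl group passes to trivalent chromium, the vinylchromium adds to the C7 aldehyde, and the chromium alkoxide is hydrolysed on work-up. The closest known reaction type is the Nozaki–Hiyama–Kishi macrocyclisation of ω-formyl vinyl iodides. The 19-membered ring closes in an exo-trig sense by attack of C8 on the C7 carbonyl carbon, with high dilution to suppress dimers and with the anilide, the (2E,4Z)-diene and the trisubstituted alkene limiting the conformational freedom of the chain. The new C7 stereocentre is controlled by C6 in a Felkin–Anh sense, the nucleophile entering anti to the C5 alkenyl group, which should give the 6,7-syn (7R) carbinol. The step needs chemoselectivity for the aldehyde and an intact C6; the first is secured because the organochromium reagent is not basic and ignores the amide, the diene and the silyl ether, the second because the medium is neutral and the aldehyde is used immediately.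

Step 22
Reactants: 28 macrocyclic C7 allylic alcohol
Product: 30 macrocyclic C7 carbamate (15-O-tert-butyldimethylsilyl; dimethoxyarene), via N-trichloroacetylcarbamate 29 (not isolated)
Conditions: Cl3CC(O)NCO, CH2Cl2, 0 °C; then K2CO3, MeOH, rt
Reagents that add atoms: trichloroacetyl isocyanate, O=C=NC(=O)C(Cl)(Cl)Cl
Why: carbamoylation by addition of the secondary alcohol to the acyl isocyanate and mild methanolysis of the trichloroacetyl group, with C7 untouched and the much less nucleophilic anilide N–H expected not to react.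

Step 23
Reactants: 30 macrocyclic C7 carbamate
Product: 31 macrocyclic C7 carbamate with free C15 alcohol (dimethoxyarene)
Conditions: HF·pyridine, THF, 0 °C → rt
Reagents that add atoms: none
Why: fluoride-mediated cleavage of the remaining secondary silyl ether under mildly acidic conditions that the primary carbamate and the lactam should tolerate.

Step 24
Reactants: 31 macrocyclic C7 carbamate with free C15 alcohol
Product: 32 CNP0557283.1 (the target aminoquinone)
Conditions: (NH4)2Ce(NO3)6, MeCN/H2O, −10 → 0 °C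
Reagents that add atoms: water, O
Why: oxidative demethylation of the 1,4-dimethoxyarene by tetravalent cerium (two one-electron oxidations, water adding at C18 and C21 and methanol leaving) should give the para-quinone while the acylamino group stays on C20, and it is faster than oxidation of the C15 carbinol.

**Compound list**

1 | 2-hydroxy-5-methoxy-3-nitrobenzaldehyde | COc1cc(C=O)c(O)c([N+](=O)[O-])c1 | starting material
2 | 2,5-dimethoxy-3-nitrobenzaldehyde | COc1cc(C=O)c(OC)c([N+](=O)[O-])c1 | intermediate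
3 | diisopinocampheylborinate ester of 4 (not isolated) | C=C[C@H](C)[C@@H](OB([C@H]1C[C@H]2C[C@@H]([C@@H]1C)C2(C)C)[C@H]1C[C@H]2C[C@@H]([C@@H]1C)C2(C)C)c1cc(OC)cc([N+](=O)[O-])c1OC | intermediate
4 | (1R,2S)-1-(2,5-dimethoxy-3-nitrophenyl)-2-methylbut-3-en-1-ol | C=C[C@H](C)[C@@H](O)c1cc(OC)cc([N+](=O)[O-])c1OC | intermediate
5 | tert-butyl{[(1R,2S)-1-(2,5-dimethoxy-3-nitrophenyl)-2-methylbut-3-en-1-yl]oxy}dimethylsilane | C=C[C@H](C)[C@@H](O[Si](C)(C)C(C)(C)C)c1cc(OC)cc([N+](=O)[O-])c1OC | intermediate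
6 | 9-[(3S,4R)-4-(tert-butyldimethylsilyloxy)-4-(2,5-dimethoxy-3-nitrophenyl)-3-methylbutyl]-9-borabicyclo[3.3.1]nonane (not isolated) | C1CCC2CCCC1B2CC[C@H](C)[C@@H](O[Si](C)(C)C(C)(C)C)c1cc(OC)cc([N+](=O)[O-])c1OC | intermediate
7 | (3S,4R)-4-(tert-butyldimethylsilyloxy)-4-(2,5-dimethoxy-3-nitrophenyl)-3-methylbutan-1-ol | OCC[C@H](C)[C@@H](O[Si](C)(C)C(C)(C)C)c1cc(OC)cc([N+](=O)[O-])c1OC | intermediate
8 | (3S,4R)-4-(tert-butyldimethylsilyloxy)-4-(2,5-dimethoxy-3-nitrophenyl)-3-methylbutanal | O=CC[C@H](C)[C@@H](O[Si](C)(C)C(C)(C)C)c1cc(OC)cc([N+](=O)[O-])c1OC | intermediate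
9 | (2E,4S,6S,7R)-7-(tert-butyldimethylsilyloxy)-7-(2,5-dimethoxy-3-nitrophenyl)-6-methylhept-2-en-4-ol | C/C=C/[C@@H](O)C[C@H](C)[C@@H](O[Si](C)(C)C(C)(C)C)c1cc(OC)cc([N+](=O)[O-])c1OC | intermediate
10 | (1S,3S,4R)-4-(tert-butyldimethylsilyloxy)-4-(2,5-dimethoxy-3-nitrophenyl)-3-methyl-1-[(2S,3S)-3-methyloxiran-2-yl]butan-1-ol | C[C@@H]1O[C@H]1[C@@H](O)C[C@H](C)[C@@H](O[Si](C)(C)C(C)(C)C)c1cc(OC)cc([N+](=O)[O-])c1OC | intermediate
11 | (1R,2S,4S,5R,6S)-1-(tert-butyldimethylsilyloxy)-1-(2,5-dimethoxy-3-nitrophenyl)-2,6-dimethylnon-7-yne-4,5-diol | CC#C[C@H](C)[C@@H](O)[C@@H](O)C[C@H](C)[C@@H](O[Si](C)(C)C(C)(C)C)c1cc(OC)cc([N+](=O)[O-])c1OC | intermediate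
12 | tert-butyl{[(1R,2S,4S,5R,6S)-1-(2,5-dimethoxy-3-nitrophenyl)-4,5-dimethoxy-2,6-dimethylnon-7-yn-1-yl]oxy}dimethylsilane | CC#C[C@H](C)[C@@H](OC)[C@@H](OC)C[C@H](C)[C@@H](O[Si](C)(C)C(C)(C)C)c1cc(OC)cc([N+](=O)[O-])c1OC | intermediate
13 | tert-butyl{[(1R,2S,4S,5R,6S,7E)-1-(2,5-dimethoxy-3-nitrophenyl)-4,5-dimethoxy-2,6-dimethyl-8-(tributylstannyl)non-7-en-1-yl]oxy}dimethylsilane (not isolated) | CCCC[Sn](CCCC)(CCCC)/C(C)=C/[C@H](C)[C@@H](OC)[C@@H](OC)C[C@H](C)[C@@H](O[Si](C)(C)C(C)(C)C)c1cc(OC)cc([N+](=O)[O-])c1OC | intermediate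
14 | tert-butyl{[(1R,2S,4S,5R,6S,7E)-1-(2,5-dimethoxy-3-nitrophenyl)-8-iodo-4,5-dimethoxy-2,6-dimethylnon-7-en-1-yl]oxy}dimethylsilane | I/C(C)=C/[C@H](C)[C@@H](OC)[C@@H](OC)C[C@H](C)[C@@H](O[Si](C)(C)C(C)(C)C)c1cc(OC)cc([N+](=O)[O-])c1OC | intermediate
15 | 3-[(1R,2S,4S,5R,6S,7E)-1-(tert-butyldimethylsilyloxy)-8-iodo-4,5-dimethoxy-2,6-dimethylnon-7-en-1-yl]-2,5-dimethoxyaniline | I/C(C)=C/[C@H](C)[C@@H](OC)[C@@H](OC)C[C@H](C)[C@@H](O[Si](C)(C)C(C)(C)C)c1cc(OC)cc(N)c1OC | intermediate
16 | methyl (R)-3-hydroxy-2-methylpropanoate | COC(=O)[C@H](C)CO | starting material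
17 | methyl (R)-3-(tert-butyldimethylsilyloxy)-2-methylpropanoate | COC(=O)[C@H](C)CO[Si](C)(C)C(C)(C)C | intermediate
18 | (R)-3-(tert-butyldimethylsilyloxy)-2-methylpropanal | O=C[C@H](C)CO[Si](C)(C)C(C)(C)C | intermediate
19 | methyl (2Z,4S)-5-(tert-butyldimethylsilyloxy)-4-methylpent-2-enoate | COC(=O)/C=C\[C@H](C)CO[Si](C)(C)C(C)(C)C | intermediate
20 | (2Z,4S)-5-(tert-butyldimethylsilyloxy)-4-methylpent-2-en-1-ol | OC/C=C\[C@H](C)CO[Si](C)(C)C(C)(C)C | intermediate
21 | (2Z,4S)-5-(tert-butyldimethylsilyloxy)-4-methylpent-2-enal (not isolated) | O=C/C=C\[C@H](C)CO[Si](C)(C)C(C)(C)C | intermediate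
22 | ethyl (2E,4Z,6S)-7-(tert-butyldimethylsilyloxy)-2,6-dimethylhepta-2,4-dienoate | CCOC(=O)/C(C)=C/C=C\[C@H](C)CO[Si](C)(C)C(C)(C)C | intermediate
23 | (2E,4Z,6S)-7-(tert-butyldimethylsilyloxy)-2,6-dimethylhepta-2,4-dienoic acid | OC(=O)/C(C)=C/C=C\[C@H](C)CO[Si](C)(C)C(C)(C)C | intermediate
24 | (2E,4Z,6S)-7-(tert-butyldimethylsilyloxy)-2,6-dimethylhepta-2,4-dienoyl chloride (not isolated) | ClC(=O)/C(C)=C/C=C\[C@H](C)CO[Si](C)(C)C(C)(C)C | intermediate
25 | seco anilide with C7 and C15 silyl ethers | I/C(C)=C/[C@H](C)[C@@H](OC)[C@@H](OC)C[C@H](C)[C@@H](O[Si](C)(C)C(C)(C)C)c1cc(OC)cc(NC(=O)/C(C)=C/C=C\[C@H](C)CO[Si](C)(C)C(C)(C)C)c1OC | intermediate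
26 | seco anilide with free C7 alcohol | I/C(C)=C/[C@H](C)[C@@H](OC)[C@@H](OC)C[C@H](C)[C@@H](O[Si](C)(C)C(C)(C)C)c1cc(OC)cc(NC(=O)/C(C)=C/C=C\[C@H](C)CO)c1OC | intermediate
27 | seco anilide with C8 vinyl iodide and C7 aldehyde (cyclisation precursor) | I/C(C)=C/[C@H](C)[C@@H](OC)[C@@H](OC)C[C@H](C)[C@@H](O[Si](C)(C)C(C)(C)C)c1cc(OC)cc(NC(=O)/C(C)=C/C=C\[C@H](C)C=O)c1OC | intermediate
28 | macrocyclic C7 allylic alcohol (15-O-silyl, dimethoxyarene) | CO[C@H]1[C@@H](OC)C[C@H](C)[C@@H](O[Si](C)(C)C(C)(C)C)c2cc(OC)cc(NC(=O)/C(C)=C/C=C\[C@H](C)[C@@H](O)/C(C)=C/[C@@H]1C)c2OC | intermediate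
29 | macrocyclic C7 N-trichloroacetylcarbamate (not isolated) | CO[C@H]1[C@@H](OC)C[C@H](C)[C@@H](O[Si](C)(C)C(C)(C)C)c2cc(OC)cc(NC(=O)/C(C)=C/C=C\[C@H](C)[C@@H](OC(=O)NC(=O)C(Cl)(Cl)Cl)/C(C)=C/[C@@H]1C)c2OC | intermediate
30 | macrocyclic C7 carbamate (15-O-silyl, dimethoxyarene) | CO[C@H]1[C@@H](OC)C[C@H](C)[C@@H](O[Si](C)(C)C(C)(C)C)c2cc(OC)cc(NC(=O)/C(C)=C/C=C\[C@H](C)[C@@H](OC(N)=O)/C(C)=C/[C@@H]1C)c2OC | intermediate
31 | macrocyclic C7 carbamate with free C15 alcohol (dimethoxyarene) | CO[C@H]1[C@@H](OC)C[C@H](C)[C@@H](O)c2cc(OC)cc(NC(=O)/C(C)=C/C=C\[C@H](C)[C@@H](OC(N)=O)/C(C)=C/[C@@H]1C)c2OC | intermediate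
32 | CNP0557283.1 | CO[C@H]1[C@@H](OC)C[C@H](C)[C@@H](O)C2=CC(=O)C=C(NC(=O)/C(C)=C/C=C\[C@H](C)[C@@H](OC(N)=O)/C(C)=C/[C@@H]1C)C2=O | target

**Count**

Total: 24 steps. Longest linear sequence: 18 steps (steps 1–11, then 18–24); the C1–C7 acid takes 6 steps (12–17).

**Steps most likely to fail**

Step 21. The macrocyclic transition state may override the Felkin preference, so that addition to the C7 aldehyde occurs on both faces or mainly on the wrong one; slow ring closure would also give the aldehyde time to epimerise at C6 or to couple between molecules. The fallback sets C7 by ketone reduction instead of by addition and keeps the same ring closure. It sets out from 28 obtained together with its C7 epimer. Oxidation of the mixture with Dess–Martin periodinane (NaHCO3, CH2Cl2, 0 °C) should give the macrocyclic C7 ketone F1. Reduction of F1 with 2-methyl-CBS-oxazaborolidine (enantiomer chosen to deliver 7R) and catecholborane (toluene, −78 °C; Corey–Bakshi–Shibata reduction, the alkenyl group acting as the large substituent) should return to 28 under reagent control. Both operations are neutral, so C6 should hold.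

Step 8. The alane may attack C11 instead of C10, or be consumed by complexation with or reduction of the nitro group. The fallback replaces alkoxide-directed delivery by external Lewis-acid activation of an O-alkylated epoxide. It sets out from 10. Methylation of the C12 hydroxyl (Me3OBF4, 1,8-bis(dimethylamino)naphthalene, CH2Cl2) should give the epoxy methyl ether F2. Opening of F2 with prop-1-ynyllithium and BF3·OEt2 (THF, −78 °C) should take place at C10, the epoxide carbon remote from the inductively deactivating C12 methoxy group, with inversion, to give the alkynyl alcohol F3. Methylation of F3 under the conditions of step 9 comes back to the route at 12.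

Step 6. Facial control by the amino-alcohol ligand may be poor on this α-unbranched aldehyde, and ethyl transfer or zinc-alkoxide-induced self-aldolisation may compete. The fallback sets C12 by ketone reduction. It sets out from 9 obtained as a mixture with its C12 epimer. Dess–Martin oxidation (NaHCO3, CH2Cl2) should give the enone F4. Reduction of F4 with (R)-2-methyl-CBS-oxazaborolidine and catecholborane (toluene, −78 °C) should return to 9, after which the matched epoxidation of step 7 removes residual C12 epimer.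

**Further compounds**

F1 | step 21 | macrocyclic C7 ketone (15-O-silyl, dimethoxyarene) | CO[C@H]1[C@@H](OC)C[C@H](C)[C@@H](O[Si](C)(C)C(C)(C)C)c2cc(OC)cc(NC(=O)/C(C)=C/C=C\[C@H](C)C(=O)/C(C)=C/[C@@H]1C)c2OC
F2 | step 8 | tert-butyl{[(1R,2S,4S)-1-(2,5-dimethoxy-3-nitrophenyl)-4-methoxy-2-methyl-4-[(2R,3S)-3-methyloxiran-2-yl]butyl]oxy}dimethylsilane | C[C@@H]1O[C@H]1[C@@H](OC)C[C@H](C)[C@@H](O[Si](C)(C)C(C)(C)C)c1cc(OC)cc([N+](=O)[O-])c1OC
F3 | step 8 | (3S,4R,5S,7S,8R)-8-(tert-butyldimethylsilyloxy)-8-(2,5-dimethoxy-3-nitrophenyl)-5-methoxy-3,7-dimethyloct-1-ynyl methyl alcohol: (4S,5R,6S,8S,9R)-9-(tert-butyldimethylsilyloxy)-9-(2,5-dimethoxy-3-nitrophenyl)-6-methoxy-4,8-dimethylnon-2-yn-5-ol | CC#C[C@H](C)[C@@H](O)[C@@H](OC)C[C@H](C)[C@@H](O[Si](C)(C)C(C)(C)C)c1cc(OC)cc([N+](=O)[O-])c1OC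
F4 | step 6 | (2E,6S,7R)-7-(tert-butyldimethylsilyloxy)-7-(2,5-dimethoxy-3-nitrophenyl)-6-methylhept-2-en-4-one | C/C=C/C(=O)C[C@H](C)[C@@H](O[Si](C)(C)C(C)(C)C)c1cc(OC)cc([N+](=O)[O-])c1OC
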